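**Retrosynthetic overview**

1. The target is a trans-α,β-dibenzyl-γ-butyrolactone: the α-benzyl group carries an erythro arylglycerol β-aryl ether, and the β-benzyl carbon sits on C5 of a trans-2-aryl-3-(hydroxymethyl)-2,3-dihydrobenzofuran.
2. Key disconnection: the bond between ring C3 of the oxolan-2-one (the carbon α to the lactone C=O) and the benzylic CH2 of the ether-bearing arene. It is made by C-benzylation of a lactone lithium enolate that is generated in the same flask by 1,4-addition of a lithiated 2-aryl-1,3-dithiane (the dihydrobenzofuran half) to (5R)-5-menthyloxyfuran-2(5H)-one, so both lactone stereocentres and both benzylic C–C bonds arise in one operation.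
3. Enabling feature: the ring C2 carbonyl makes ring C3 an enolate carbon and, in the butenolide, polarises C3=C4 for conjugate addition; the CH2 to be attached is benzylic and para to an ether oxygen, so its bromide is a good SN2 partner; the five-membered ring relays the C5 acetal stereocentre to C4 and C4 to C3 (all trans).
4. Fragments: the benzylic bromide comes from an Evans syn-aldol of an aryloxyacetyl imide followed by Mitsunobu inversion (erythro); the dithiane comes from an Evans syn-aldol of an arylacetyl imide followed by acid-mediated closure of the dihydrofuran ring (trans).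
5. Ring order: dihydrofuran ring of the benzofuran (step 18); lactone ring brought in as the butenolide (step 22), opened and re-closed when the auxiliary carbon is reduced (step 25); desulfurization, desilylation and hydrogenolysis finish the route.

Key step: step 23

Abbreviations used in names: TBS = tert-butyldimethylsilyl; Bn = benzyl; MOM = methoxymethyl; menthyl = (1R,2S,5R)-2-isopropyl-5-methylcyclohexyl; ArA-CH2 = 4-{[(1R,2S)-1-[4-(benzyloxy)-3-methoxyphenyl]-1,3-bis(TBS-oxy)propan-2-yl]oxy}-3-methoxybenzyl; ArB = (2S,3R)-2-[4-(benzyloxy)-3-methoxyphenyl]-3-[(TBS-oxy)methyl]-7-methoxy-2,3-dihydro-1-benzofuran-5-yl.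

**Fragment A: the benzylic bromide (steps 1–10)**

Step 1
Reactants: 1 (R)-4-benzyloxazolidin-2-one; 2 chloroacetyl chloride
Product: 4 (R)-4-benzyl-3-(chloroacetyl)oxazolidin-2-one, via N-lithio oxazolidinone 3 (not isolated)
Conditions: n-BuLi, THF, −78 °C; then 2, −78 → 0 °C
Reagents that add atoms: none
Why: N-acylation of the lithiated carbamate nitrogen by the acid chloride is the standard entry to N-acyl oxazolidinone imides and leaves the auxiliary stereocentre untouched.

Step 2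
Reactants: 4 chloroacetyl imide; 5 methyl 4-hydroxy-3-methoxybenzoate (methyl vanillate)
Product: 6 methyl 4-{2-[(R)-4-benzyl-2-oxooxazolidin-3-yl]-2-oxoethoxy}-3-methoxybenzoate
Conditions: K2CO3, NaI (cat.), acetone, 50 °C
Reagents that add atoms: none
Why: Williamson ether synthesis, in which the phenoxide displaces the chloride of the carbonyl-activated α-chloro imide by SN2.

Step 3
Reactants: 6 aryloxyacetyl imide; 7 4-(benzyloxy)-3-methoxybenzaldehyde
Product: 9 methyl 4-{[(1S,2R)-1-[4-(benzyloxy)-3-methoxyphenyl]-3-[(R)-4-benzyl-2-oxooxazolidin-3-yl]-1-hydroxy-3-oxopropan-2-yl]oxy}-3-methoxybenzoate, via dibutylboron Z-enolate 8 (not isolated)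
Conditions: Bu2BOTf, iPr2NEt, CH2Cl2, −78 → 0 °C; then 7, −78 → 0 °C; pH 7 buffer, MeOH, H2O2, 0 °C
Reagents that add atoms: none
Why: Evans syn-aldol reaction, in which the Z-boron enolate reacts through a closed chair (Zimmerman–Traxler) transition state on the face away from the benzyl group of the (R)-auxiliary; this sets the aryloxy-bearing carbon in the configuration the target needs and gives the carbinol carbon as S (threo series), to be inverted in step 6.

Step 4
Reactants: 9 syn-aldol imide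
Product: 10 methyl 4-{[(1S,2S)-1-[4-(benzyloxy)-3-methoxyphenyl]-1,3-dihydroxypropan-2-yl]oxy}-3-methoxybenzoate
Conditions: NaBH4, THF/H2O, 0 °C → rt
Reagents that add atoms: none
Why: reductive cleavage of the N-acyl oxazolidinone, in which borohydride in wet THF reduces the activated imide carbonyl to the primary alcohol and releases the auxiliary while the methyl benzoate and both stereocentres stay untouched.

Step 5
Reactants: 10 threo diol
Product: 11 methyl 4-{[(1S,2S)-1-[4-(benzyloxy)-3-methoxyphenyl]-1-hydroxy-3-(TBS-oxy)propan-2-yl]oxy}-3-methoxybenzoate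
Conditions: TBSCl, imidazole, CH2Cl2, 0 °C
Reagents that add atoms: tert-butyldimethylsilyl chloride, CC(C)(C)[Si](C)(C)Cl
Why: silyl ether formation that is selective for the primary hydroxyl over the hindered secondary benzylic one.

Step 6
Reactants: 11 mono-silyl ether
Product: 12 (1R,2S)-1-[4-(benzyloxy)-3-methoxyphenyl]-2-[2-methoxy-4-(methoxycarbonyl)phenoxy]-3-(TBS-oxy)propyl 4-nitrobenzoate
Conditions: 4-nitrobenzoic acid, PPh3, DIAD, toluene, −20 °C → rt
Reagents that add atoms: 4-nitrobenzoic acid, OC(=O)c1ccc(cc1)[N+](=O)[O-]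
Why: Mitsunobu reaction, in which the carboxylate displaces the alkoxyphosphonium group by SN2 with inversion, turning the (1S) carbinol into the (1R) ester and so the threo into the erythro series.

Step 7
Reactants: 12 4-nitrobenzoate
Product: 13 methyl 4-{[(1R,2S)-1-[4-(benzyloxy)-3-methoxyphenyl]-1-hydroxy-3-(TBS-oxy)propan-2-yl]oxy}-3-methoxybenzoate
Conditions: K2CO3 (cat.), MeOH, 0 °C → rt
Reagents that add atoms: none
Why: methanolysis (transesterification) of the activated 4-nitrobenzoate frees the erythro alcohol with retention and changes neither the silyl ether nor the methyl benzoate.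

Step 8
Reactants: 13 erythro alcohol
Product: 14 methyl 4-{[(1R,2S)-1-[4-(benzyloxy)-3-methoxyphenyl]-1,3-bis(TBS-oxy)propan-2-yl]oxy}-3-methoxybenzoate
Conditions: TBSOTf, 2,6-lutidine, CH2Cl2, −78 → 0 °C
Reagents that add atoms: tert-butyldimethylsilyl trifluoromethanesulfonate, CC(C)(C)[Si](C)(C)OS(=O)(=O)C(F)(F)F
Why: silylation of the hindered secondary benzylic alcohol with the silyl triflate and a non-nucleophilic base.

Step 9
Reactants: 14 bis-silyl ether ester
Product: 15 (4-{[(1R,2S)-1-[4-(benzyloxy)-3-methoxyphenyl]-1,3-bis(TBS-oxy)propan-2-yl]oxy}-3-methoxyphenyl)methanol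
Conditions: iBu2AlH, CH2Cl2, −78 → 0 °C; aq. KNaC4H4O6
Reagents that add atoms: none
Why: hydride reduction of the aryl methyl ester to the benzylic alcohol, to which silyl and benzyl ethers are inert.

Step 10
Reactants: 15 benzylic alcohol
Product: 16 1-(benzyloxy)-4-[(1R,2S)-2-[4-(bromomethyl)-2-methoxyphenoxy]-1,3-bis(TBS-oxy)propyl]-2-methoxybenzene (ArA-CH2Br)
Conditions: CBr4, PPh3, CH2Cl2, 0 °C
Reagents that add atoms: tetrabromomethane, BrC(Br)(Br)Br
Why: Appel reaction, which converts the primary benzylic alcohol into the bromide under neutral conditions that spare the silyl ethers.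

**Fragment B: the dithiane (steps 11–21)**

Step 11
Reactants: 17 2-allyl-6-methoxyphenol
Product: 18 2-allyl-4-bromo-6-methoxyphenol
Conditions: NBS, MeCN, 0 °C
Reagents that add atoms: N-bromosuccinimide, O=C1CCC(=O)N1Br
Why: electrophilic aromatic bromination, in which the only free position para to the hydroxyl should react much faster than the isolated terminal alkene.

Step 12
Reactants: 18 bromophenol
Product: 19 1-allyl-5-bromo-3-methoxy-2-(methoxymethoxy)benzene
Conditions: MOMCl, iPr2NEt, CH2Cl2, 0 → 40 °C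
Reagents that add atoms: chloromethyl methyl ether, COCCl
Why: O-alkylation of the phenol gives a MOM acetal that survives base and oxidants and is removed by the acid of step 18.

Step 13
Reactants: 19 MOM ether
Product: 20 2-[5-bromo-3-methoxy-2-(methoxymethoxy)phenyl]acetaldehyde
Conditions: OsO4 (cat.), NaIO4, 2,6-lutidine, dioxane/H2O, rt
Reagents that add atoms: osmium tetroxide, O=[Os](=O)(=O)=O; sodium periodate, [Na+].[O-]I(=O)(=O)=O
Why: Lemieux–Johnson oxidation, in which dihydroxylation of the terminal alkene and periodate cleavage of the diol shorten the allyl group to the arylacetaldehyde.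

Step 14
Reactants: 20 arylacetaldehyde
Product: 21 2-[5-bromo-3-methoxy-2-(methoxymethoxy)phenyl]acetic acid
Conditions: NaClO2, NaH2PO4, 2-methylbut-2-ene, t-BuOH/H2O, rt
Reagents that add atoms: sodium chlorite, [Na+].[O-]Cl=O
Why: Pinnick oxidation of the aldehyde to the acid under buffered conditions that the MOM ether and the aryl bromide tolerate.

Step 15
Reactants: 21 arylacetic acid; 22 (S)-4-benzyloxazolidin-2-one
Product: 24 (S)-4-benzyl-3-{2-[5-bromo-3-methoxy-2-(methoxymethoxy)phenyl]acetyl}oxazolidin-2-one, via mixed pivalic anhydride 23 (not isolated)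
Conditions: PivCl, Et3N, THF, −20 °C; then 22, LiCl, rt
Reagents that add atoms: none
Why: N-acylation of the oxazolidinone by the mixed pivalic anhydride (LiCl-assisted), which is attacked at the less hindered arylacetyl carbonyl.

Step 16
Reactants: 24 arylacetyl imide; 7 4-(benzyloxy)-3-methoxybenzaldehyde
Product: 26 (S)-4-benzyl-3-{(2S,3S)-3-[4-(benzyloxy)-3-methoxyphenyl]-2-[5-bromo-3-methoxy-2-(methoxymethoxy)phenyl]-3-hydroxypropanoyl}oxazolidin-2-one, via dibutylboron Z-enolate 25 (not isolated)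
Conditions: Bu2BOTf, iPr2NEt, CH2Cl2, −78 → 0 °C; then 7, −78 → 0 °C; pH 7 buffer, MeOH, H2O2, 0 °C
Reagents that add atoms: none
Why: Evans syn-aldol reaction through the closed chair transition state of the Z-boron enolate, with attack on the face away from the benzyl group of the (S)-auxiliary; this sets the aryl-bearing carbon as 2S (the later C3 of the dihydrobenzofuran, R there) and the carbinol carbon as 3S.

Step 17
Reactants: 26 syn-aldol imide
Product: 27 (1S,2R)-1-[4-(benzyloxy)-3-methoxyphenyl]-2-[5-bromo-3-methoxy-2-(methoxymethoxy)phenyl]propane-1,3-diol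
Conditions: LiBH4, MeOH (1 equiv), THF, 0 °C
Reagents that add atoms: none
Why: reductive removal of the auxiliary from the imide gives the 1,3-diol without touching the stereocentres or the aryl bromide.

Step 18
Reactants: 27 MOM-protected diol
Product: 29 [(2S,3R)-2-[4-(benzyloxy)-3-methoxyphenyl]-5-bromo-7-methoxy-2,3-dihydro-1-benzofuran-3-yl]methanol, via phenol triol 28 (not isolated)
Conditions: HCl (conc., cat.), MeOH/THF, rt → 45 °C
Reagents that add atoms: none
Why: acid cleaves the MOM acetal and ionizes the para-alkoxybenzylic alcohol, and the phenol oxygen captures the benzylic cation in a 5-exo ring closure (SN1-type cyclodehydration) that is reversible and should give the more stable 2,3-trans ring, so C2 is set as S by the fixed C3 centre.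

Step 19
Reactants: 29 dihydrobenzofuran alcohol
Product: 30 {[(2S,3R)-2-[4-(benzyloxy)-3-methoxyphenyl]-5-bromo-7-methoxy-2,3-dihydro-1-benzofuran-3-yl]methoxy}(tert-butyl)dimethylsilane (ArB-Br)
Conditions: TBSCl, imidazole, DMF, rt
Reagents that add atoms: tert-butyldimethylsilyl chloride, CC(C)(C)[Si](C)(C)Cl
Why: silyl ether formation at the primary alcohol, needed before the organolithium steps.

Step 20
Reactants: 30 aryl bromide
Product: 32 (2S,3R)-2-[4-(benzyloxy)-3-methoxyphenyl]-3-[(TBS-oxy)methyl]-7-methoxy-2,3-dihydro-1-benzofuran-5-carbaldehyde (ArB-CHO), via aryllithium 31 (not isolated)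
Conditions: n-BuLi, THF, −78 °C; then DMF, −78 → 0 °C; aq. NH4Cl
Reagents that add atoms: N,N-dimethylformamide, CN(C)C=O
Why: bromine–lithium exchange followed by formylation of the aryllithium with DMF (Bouveault-type aldehyde synthesis).

Step 21
Reactants: 32 aldehyde
Product: 33 2-(ArB)-1,3-dithiane
Conditions: HS(CH2)3SH, MgBr2·OEt2, Et2O/CH2Cl2, rt
Reagents that add atoms: propane-1,3-dithiol, SCCCS
Why: Lewis-acid-mediated dithioacetalization of the aldehyde, with a mild magnesium Lewis acid chosen to spare the benzylic aryl ether of the dihydrofuran ring and the silyl ether.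

**Butenolide (step 22)**

Step 22
Reactants: 34 5-hydroxyfuran-2(5H)-one; 35 (−)-menthol
Product: 36 (5R)-5-(menthyloxy)furan-2(5H)-one
Conditions: camphorsulfonic acid (cat.), toluene, reflux (Dean–Stark); crystallization from petroleum ether
Reagents that add atoms: none
Why: acid-catalysed acetalization of the cyclic hemiacylal with the chiral alcohol, in which the C5 epimers interconvert under the acid and the (5R) epimer is expected to be obtained pure by crystallization, the mother liquor being re-equilibrated.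

**Fragment union and endgame (steps 23–27)**

Step 23
Reactants: 33 2-(ArB)-1,3-dithiane; 36 (5R)-5-(menthyloxy)furan-2(5H)-one; 16 ArA-CH2Br
Product: 39 (3R,4R,5R)-3-(ArA-CH2)-4-[2-(ArB)-1,3-dithian-2-yl]-5-(menthyloxy)oxolan-2-one, via lithiated dithiane 37 (not isolated), via lithium enolate 38 (not isolated)
Conditions: n-BuLi, THF, −78 → −20 °C; then 36, −78 °C; then 16, DMPU, −78 → −30 °C
Reagents that add atoms: none
Why: n-BuLi removes the dithiane C2 proton of 33 to give the sulfur-stabilised benzylic anion 37, which adds 1,4 to the enone of butenolide 36 anti to the C5 menthyloxy group and gives lithium enolate 38; this enolate is then C-benzylated by bromide 16 in an SN2 step on the face away from the bulky C4 dithianyl substituent, which forms the C3–CH2 bond. The closest known reaction type is the tandem conjugate addition–enolate alkylation of lithiated 2-aryl-1,3-dithianes with 5-alkoxyfuran-2(5H)-ones used for trans-dibenzylbutyrolactone lignans. No ring is closed in this step; the lactone ring is carried in intact by 36. The C4 stereocentre (R) is controlled by the C5 acetal stereocentre of the auxiliary (attack anti to the menthyloxy group) and the C3 stereocentre (R) by the new C4 substituent (alkylation trans to it), while the stereocentres of the two large fragments are remote from the reacting carbons and should not interfere. The step needs 1,4- over 1,2-addition, which the soft, delocalised dithianyl anion and the unhindered β-carbon of the butenolide secure, and it needs C- over O-alkylation and mono-alkylation, which the lithium enolate, the reactive para-alkoxybenzylic bromide and the congestion around C3 of the product secure.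

Step 24
Reactants: 39 dithianyl lactone acetal
Product: 40 (3R,4R,5R)-3-(ArA-CH2)-4-(ArB-CH2)-5-(menthyloxy)oxolan-2-one
Conditions: NiCl2·6H2O, NaBH4, MeOH/THF, 0 °C
Reagents that add atoms: none
Why: reductive desulfurization of the benzylic dithioacetal by nickel boride (Ni2B) made in the flask replaces both C–S bonds by C–H without touching benzyl ethers, silyl ethers or the ring stereocentres.

Step 25
Reactants: 40 lactone acetal
Product: 42 (3R,4R)-3-(ArA-CH2)-4-(ArB-CH2)oxolan-2-one, via potassium hydroxy carboxylate 41 (not isolated)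
Conditions: NaBH4, KOH, EtOH/THF/H2O, rt; then 1 M HCl to pH 2, 0 °C → rt
Reagents that add atoms: none
Why: hydroxide opens the acyl acetal (pseudo-ester) to the carboxylate and the aldehyde with loss of mentholate, borohydride reduces the aldehyde at once, and acidification closes the γ-hydroxy acid to the lactone (reduction–lactonization), so the auxiliary carbon ends as the ring CH2 and both ring stereocentres are kept.

Step 26
Reactants: 42 tris-silyl lactone
Product: 43 (3R,4R)-3-{4-[(1R,2S)-1-[4-(benzyloxy)-3-methoxyphenyl]-1,3-dihydroxypropan-2-yl]oxy-3-methoxybenzyl}-4-{[(2S,3R)-2-[4-(benzyloxy)-3-methoxyphenyl]-3-(hydroxymethyl)-7-methoxy-2,3-dihydro-1-benzofuran-5-yl]methyl}oxolan-2-one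
Conditions: Bu4NF, AcOH, THF, rt
Reagents that add atoms: none
Why: fluoride-mediated cleavage of the three silyl ethers, buffered with acetic acid so that the lactone and the benzylic alcohol are not exposed to strong base.

Step 27
Reactants: 43 bis-benzyl ether
Product: 44 (3R,4R)-3-{4-[(1R,2S)-1,3-dihydroxy-1-(4-hydroxy-3-methoxyphenyl)propan-2-yl]oxy-3-methoxybenzyl}-4-{[(2S,3R)-2-(4-hydroxy-3-methoxyphenyl)-3-(hydroxymethyl)-7-methoxy-2,3-dihydro-1-benzofuran-5-yl]methyl}oxolan-2-one (target, CNP0298853.1)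
Conditions: H2 (1 atm), 10% Pd/C, EtOAc/EtOH, rt
Reagents that add atoms: none
Why: catalytic hydrogenolysis of the two phenolic benzyl ethers at atmospheric pressure, under which the benzylic alcohol and the benzylic ether of the dihydrofuran ring are expected to survive.

**Compound list**

1 | (R)-4-benzyloxazolidin-2-one | O=C1OC[C@@H](Cc2ccccc2)N1 | starting material
2 | chloroacetyl chloride | O=C(Cl)CCl | starting material
3 | N-lithio-(R)-4-benzyloxazolidin-2-one | O=C1OC[C@@H](Cc2ccccc2)N1[Li] | intermediate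
4 | (R)-4-benzyl-3-(chloroacetyl)oxazolidin-2-one | O=C1OC[C@@H](Cc2ccccc2)N1C(=O)CCl | intermediate
5 | methyl 4-hydroxy-3-methoxybenzoate | COC(=O)c1ccc(O)c(OC)c1 | starting material
6 | methyl 4-{2-[(R)-4-benzyl-2-oxooxazolidin-3-yl]-2-oxoethoxy}-3-methoxybenzoate | O=C1OC[C@@H](Cc2ccccc2)N1C(=O)COc1ccc(C(=O)OC)cc1OC | intermediate
7 | 4-(benzyloxy)-3-methoxybenzaldehyde | O=Cc1ccc(OCc2ccccc2)c(OC)c1 | starting material
8 | (Z)-dibutylboron enolate of 6 | O=C1OC[C@@H](Cc2ccccc2)N1/C(OB(CCCC)CCCC)=C/Oc1ccc(C(=O)OC)cc1OC | intermediate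
9 | methyl 4-{[(1S,2R)-1-[4-(benzyloxy)-3-methoxyphenyl]-3-[(R)-4-benzyl-2-oxooxazolidin-3-yl]-1-hydroxy-3-oxopropan-2-yl]oxy}-3-methoxybenzoate | O=C1OC[C@@H](Cc2ccccc2)N1C(=O)[C@H](Oc1ccc(C(=O)OC)cc1OC)[C@@H](O)c1ccc(OCc2ccccc2)c(OC)c1 | intermediate
10 | methyl 4-{[(1S,2S)-1-[4-(benzyloxy)-3-methoxyphenyl]-1,3-dihydroxypropan-2-yl]oxy}-3-methoxybenzoate | OC[C@H](Oc1ccc(C(=O)OC)cc1OC)[C@@H](O)c1ccc(OCc2ccccc2)c(OC)c1 | intermediate
11 | methyl 4-{[(1S,2S)-1-[4-(benzyloxy)-3-methoxyphenyl]-1-hydroxy-3-(TBS-oxy)propan-2-yl]oxy}-3-methoxybenzoate | CC(C)(C)[Si](C)(C)OC[C@H](Oc1ccc(C(=O)OC)cc1OC)[C@@H](O)c1ccc(OCc2ccccc2)c(OC)c1 | intermediate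
12 | (1R,2S)-1-[4-(benzyloxy)-3-methoxyphenyl]-2-[2-methoxy-4-(methoxycarbonyl)phenoxy]-3-(TBS-oxy)propyl 4-nitrobenzoate | CC(C)(C)[Si](C)(C)OC[C@H](Oc1ccc(C(=O)OC)cc1OC)[C@H](OC(=O)c1ccc(cc1)[N+](=O)[O-])c1ccc(OCc2ccccc2)c(OC)c1 | intermediate
13 | methyl 4-{[(1R,2S)-1-[4-(benzyloxy)-3-methoxyphenyl]-1-hydroxy-3-(TBS-oxy)propan-2-yl]oxy}-3-methoxybenzoate | CC(C)(C)[Si](C)(C)OC[C@H](Oc1ccc(C(=O)OC)cc1OC)[C@H](O)c1ccc(OCc2ccccc2)c(OC)c1 | intermediate
14 | methyl 4-{[(1R,2S)-1-[4-(benzyloxy)-3-methoxyphenyl]-1,3-bis(TBS-oxy)propan-2-yl]oxy}-3-methoxybenzoate | CC(C)(C)[Si](C)(C)OC[C@H](Oc1ccc(C(=O)OC)cc1OC)[C@H](O[Si](C)(C)C(C)(C)C)c1ccc(OCc2ccccc2)c(OC)c1 | intermediate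
15 | (4-{[(1R,2S)-1-[4-(benzyloxy)-3-methoxyphenyl]-1,3-bis(TBS-oxy)propan-2-yl]oxy}-3-methoxyphenyl)methanol | CC(C)(C)[Si](C)(C)OC[C@H](Oc1ccc(CO)cc1OC)[C@H](O[Si](C)(C)C(C)(C)C)c1ccc(OCc2ccccc2)c(OC)c1 | intermediate
16 | 1-(benzyloxy)-4-[(1R,2S)-2-[4-(bromomethyl)-2-methoxyphenoxy]-1,3-bis(TBS-oxy)propyl]-2-methoxybenzene (ArA-CH2Br) | CC(C)(C)[Si](C)(C)OC[C@H](Oc1ccc(CBr)cc1OC)[C@H](O[Si](C)(C)C(C)(C)C)c1ccc(OCc2ccccc2)c(OC)c1 | intermediate
17 | 2-allyl-6-methoxyphenol | C=CCc1cccc(OC)c1O | starting material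
18 | 2-allyl-4-bromo-6-methoxyphenol | C=CCc1cc(Br)cc(OC)c1O | intermediate
19 | 1-allyl-5-bromo-3-methoxy-2-(methoxymethoxy)benzene | C=CCc1cc(Br)cc(OC)c1OCOC | intermediate
20 | 2-[5-bromo-3-methoxy-2-(methoxymethoxy)phenyl]acetaldehyde | O=CCc1cc(Br)cc(OC)c1OCOC | intermediate
21 | 2-[5-bromo-3-methoxy-2-(methoxymethoxy)phenyl]acetic acid | OC(=O)Cc1cc(Br)cc(OC)c1OCOC | intermediate
22 | (S)-4-benzyloxazolidin-2-one | O=C1OC[C@H](Cc2ccccc2)N1 | starting material
23 | mixed anhydride of 21 and pivalic acid | CC(C)(C)C(=O)OC(=O)Cc1cc(Br)cc(OC)c1OCOC | intermediate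
24 | (S)-4-benzyl-3-{2-[5-bromo-3-methoxy-2-(methoxymethoxy)phenyl]acetyl}oxazolidin-2-one | O=C1OC[C@H](Cc2ccccc2)N1C(=O)Cc1cc(Br)cc(OC)c1OCOC | intermediate
25 | (Z)-dibutylboron enolate of 24 | O=C1OC[C@H](Cc2ccccc2)N1/C(OB(CCCC)CCCC)=C/c1cc(Br)cc(OC)c1OCOC | intermediate
26 | (S)-4-benzyl-3-{(2S,3S)-3-[4-(benzyloxy)-3-methoxyphenyl]-2-[5-bromo-3-methoxy-2-(methoxymethoxy)phenyl]-3-hydroxypropanoyl}oxazolidin-2-one | O=C1OC[C@H](Cc2ccccc2)N1C(=O)[C@@H](c1cc(Br)cc(OC)c1OCOC)[C@H](O)c1ccc(OCc2ccccc2)c(OC)c1 | intermediate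
27 | (1S,2R)-1-[4-(benzyloxy)-3-methoxyphenyl]-2-[5-bromo-3-methoxy-2-(methoxymethoxy)phenyl]propane-1,3-diol | OC[C@@H](c1cc(Br)cc(OC)c1OCOC)[C@H](O)c1ccc(OCc2ccccc2)c(OC)c1 | intermediate
28 | (1S,2R)-1-[4-(benzyloxy)-3-methoxyphenyl]-2-(5-bromo-2-hydroxy-3-methoxyphenyl)propane-1,3-diol | OC[C@@H](c1cc(Br)cc(OC)c1O)[C@H](O)c1ccc(OCc2ccccc2)c(OC)c1 | intermediate
29 | [(2S,3R)-2-[4-(benzyloxy)-3-methoxyphenyl]-5-bromo-7-methoxy-2,3-dihydro-1-benzofuran-3-yl]methanol | Brc1cc(OC)c2c(c1)[C@H](CO)[C@@H](c1ccc(OCc3ccccc3)c(OC)c1)O2 | intermediate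
30 | {[(2S,3R)-2-[4-(benzyloxy)-3-methoxyphenyl]-5-bromo-7-methoxy-2,3-dihydro-1-benzofuran-3-yl]methoxy}(tert-butyl)dimethylsilane (ArB-Br) | Brc1cc(OC)c2c(c1)[C@H](CO[Si](C)(C)C(C)(C)C)[C@@H](c1ccc(OCc3ccccc3)c(OC)c1)O2 | intermediate
31 | ArB-Li (5-lithio derivative of 30) | [Li]c1cc(OC)c2c(c1)[C@H](CO[Si](C)(C)C(C)(C)C)[C@@H](c1ccc(OCc3ccccc3)c(OC)c1)O2 | intermediate
32 | (2S,3R)-2-[4-(benzyloxy)-3-methoxyphenyl]-3-[(TBS-oxy)methyl]-7-methoxy-2,3-dihydro-1-benzofuran-5-carbaldehyde (ArB-CHO) | O=Cc1cc(OC)c2c(c1)[C@H](CO[Si](C)(C)C(C)(C)C)[C@@H](c1ccc(OCc3ccccc3)c(OC)c1)O2 | intermediate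
33 | 2-(ArB)-1,3-dithiane | S1CCCSC1c1cc(OC)c2c(c1)[C@H](CO[Si](C)(C)C(C)(C)C)[C@@H](c1ccc(OCc3ccccc3)c(OC)c1)O2 | intermediate
34 | 5-hydroxyfuran-2(5H)-one | OC1OC(=O)C=C1 | starting material
35 | (−)-menthol, (1R,2S,5R)-2-isopropyl-5-methylcyclohexan-1-ol | CC(C)[C@@H]1CC[C@@H](C)C[C@H]1O | starting material
36 | (5R)-5-(menthyloxy)furan-2(5H)-one | O=C1C=C[C@H](O[C@@H]2C[C@H](C)CC[C@H]2C(C)C)O1 | intermediate
37 | 2-lithio-2-(ArB)-1,3-dithiane | [Li]C1(SCCCS1)c1cc(OC)c2c(c1)[C@H](CO[Si](C)(C)C(C)(C)C)[C@@H](c1ccc(OCc3ccccc3)c(OC)c1)O2 | intermediate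
38 | lithium (4R,5R)-4-[2-(ArB)-1,3-dithian-2-yl]-5-(menthyloxy)-4,5-dihydrofuran-2-olate | [Li]OC1=C[C@@H](C2(SCCCS2)c2cc(OC)c3c(c2)[C@H](CO[Si](C)(C)C(C)(C)C)[C@@H](c2ccc(OCc4ccccc4)c(OC)c2)O3)[C@H](O[C@@H]2C[C@H](C)CC[C@H]2C(C)C)O1 | intermediate
39 | (3R,4R,5R)-3-(ArA-CH2)-4-[2-(ArB)-1,3-dithian-2-yl]-5-(menthyloxy)oxolan-2-one | O=C1O[C@@H](O[C@@H]2C[C@H](C)CC[C@H]2C(C)C)[C@H](C2(SCCCS2)c2cc(OC)c3c(c2)[C@H](CO[Si](C)(C)C(C)(C)C)[C@@H](c2ccc(OCc4ccccc4)c(OC)c2)O3)[C@H]1Cc1ccc(O[C@@H](CO[Si](C)(C)C(C)(C)C)[C@H](O[Si](C)(C)C(C)(C)C)c2ccc(OCc3ccccc3)c(OC)c2)c(OC)c1 | intermediate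
40 | (3R,4R,5R)-3-(ArA-CH2)-4-(ArB-CH2)-5-(menthyloxy)oxolan-2-one | O=C1O[C@@H](O[C@@H]2C[C@H](C)CC[C@H]2C(C)C)[C@H](Cc2cc(OC)c3c(c2)[C@H](CO[Si](C)(C)C(C)(C)C)[C@@H](c2ccc(OCc4ccccc4)c(OC)c2)O3)[C@H]1Cc1ccc(O[C@@H](CO[Si](C)(C)C(C)(C)C)[C@H](O[Si](C)(C)C(C)(C)C)c2ccc(OCc3ccccc3)c(OC)c2)c(OC)c1 | intermediate
41 | potassium (2R,3R)-2-(ArA-CH2)-3-(ArB-CH2)-4-hydroxybutanoate | [K+].[O-]C(=O)[C@H](Cc1ccc(O[C@@H](CO[Si](C)(C)C(C)(C)C)[C@H](O[Si](C)(C)C(C)(C)C)c2ccc(OCc3ccccc3)c(OC)c2)c(OC)c1)[C@H](CO)Cc1cc(OC)c2c(c1)[C@H](CO[Si](C)(C)C(C)(C)C)[C@@H](c1ccc(OCc3ccccc3)c(OC)c1)O2 | intermediate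
42 | (3R,4R)-3-(ArA-CH2)-4-(ArB-CH2)oxolan-2-one | O=C1OC[C@H](Cc2cc(OC)c3c(c2)[C@H](CO[Si](C)(C)C(C)(C)C)[C@@H](c2ccc(OCc4ccccc4)c(OC)c2)O3)[C@H]1Cc1ccc(O[C@@H](CO[Si](C)(C)C(C)(C)C)[C@H](O[Si](C)(C)C(C)(C)C)c2ccc(OCc3ccccc3)c(OC)c2)c(OC)c1 | intermediate
43 | (3R,4R)-3-{4-[(1R,2S)-1-[4-(benzyloxy)-3-methoxyphenyl]-1,3-dihydroxypropan-2-yl]oxy-3-methoxybenzyl}-4-{[(2S,3R)-2-[4-(benzyloxy)-3-methoxyphenyl]-3-(hydroxymethyl)-7-methoxy-2,3-dihydro-1-benzofuran-5-yl]methyl}oxolan-2-one | O=C1OC[C@H](Cc2cc(OC)c3c(c2)[C@H](CO)[C@@H](c2ccc(OCc4ccccc4)c(OC)c2)O3)[C@H]1Cc1ccc(O[C@@H](CO)[C@H](O)c2ccc(OCc3ccccc3)c(OC)c2)c(OC)c1 | intermediate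
44 | (3R,4R)-3-{4-[(1R,2S)-1,3-dihydroxy-1-(4-hydroxy-3-methoxyphenyl)propan-2-yl]oxy-3-methoxybenzyl}-4-{[(2S,3R)-2-(4-hydroxy-3-methoxyphenyl)-3-(hydroxymethyl)-7-methoxy-2,3-dihydro-1-benzofuran-5-yl]methyl}oxolan-2-one | O=C1OC[C@H](Cc2cc(OC)c3c(c2)[C@H](CO)[C@@H](c2ccc(O)c(OC)c2)O3)[C@H]1Cc1ccc(O[C@@H](CO)[C@H](O)c2ccc(O)c(OC)c2)c(OC)c1 | target

**Step count and risks**

Total: 27 steps. Longest linear sequence: 16 steps (steps 11–21 and 23–27, from 17).

The three steps most likely to fail: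

Step 23. The enolate 38 may be protonated or may react only slowly with the large, ionization-prone benzylic bromide, and the dithianyl anion may add 1,2 instead of 1,4, so the three-component coupling may stop at the conjugate adduct or give mixtures. Fallback: the two C–C bonds are made in separate operations and the auxiliary is removed before the benzylation. Setting out from dithiane 33 and butenolide 36, the anion 37 is added as in step 23 and the enolate 38 is quenched with aqueous NH4Cl to give (4R,5R)-4-[2-(ArB)-1,3-dithian-2-yl]-5-(menthyloxy)oxolan-2-one F1. Desulfurization with NiCl2·6H2O/NaBH4 gives (4R,5R)-4-(ArB-CH2)-5-(menthyloxy)oxolan-2-one F2, and NaBH4/KOH followed by acidification gives (R)-4-(ArB-CH2)oxolan-2-one F3. Deprotonation with LiN(iPr)2 in THF at −78 °C gives the lithium enolate of this lactone F4, which is benzylated by bromide 16 (DMPU) trans to the C4 substituent, the classical alkylation of β-benzylbutyrolactone enolates. The route is rejoined at 42; compounds 39, 40 and 41 are bypassed, and the auxiliary removal is moved to a small substrate.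

Step 6. The alkoxyphosphonium intermediate sits on an electron-rich benzylic carbon and may ionize, so substitution may leak through an SN1 path (loss of clean inversion) or elimination may compete. Fallback: oxidation and reduction in place of substitution. Setting out from 11, Dess–Martin periodinane (NaHCO3, CH2Cl2) gives the ketone methyl 4-{[(2S)-1-[4-(benzyloxy)-3-methoxyphenyl]-1-oxo-3-(TBS-oxy)propan-2-yl]oxy}-3-methoxybenzoate F5. Reduction with Zn(BH4)2 in Et2O at −30 °C under chelation control (zinc bridging the ketone oxygen and the aryloxy oxygen, hydride from the open face) should give the erythro alcohol, rejoining the route at 13.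

Step 21. The Lewis acid may open the benzylic C2–O bond of the dihydrofuran ring toward the dithiol or remove the silyl ether before the electron-rich aldehyde has been converted. Fallback: the dithiane ring is attached preformed instead of being built on the aldehyde. 2-Chloro-1,3-dithiane F6 is prepared from 1,3-dithiane and N-chlorosuccinimide. Setting out from bromide 30, bromine–lithium exchange (n-BuLi, THF, −78 °C) gives 31, and transmetalation with MgBr2·OEt2 gives the arylmagnesium bromide ArB-MgBr F7. Coupling of the Grignard reagent with the chlorodithiane at −30 °C → rt should give dithiane 33 directly, rejoining the route at 33 and bypassing 32.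

Further compounds
F1 | step 23 | (4R,5R)-4-[2-(ArB)-1,3-dithian-2-yl]-5-(menthyloxy)oxolan-2-one | O=C1C[C@@H](C2(SCCCS2)c2cc(OC)c3c(c2)[C@H](CO[Si](C)(C)C(C)(C)C)[C@@H](c2ccc(OCc4ccccc4)c(OC)c2)O3)[C@H](O[C@@H]2C[C@H](C)CC[C@H]2C(C)C)O1
F2 | step 23 | (4R,5R)-4-(ArB-CH2)-5-(menthyloxy)oxolan-2-one | O=C1C[C@@H](Cc2cc(OC)c3c(c2)[C@H](CO[Si](C)(C)C(C)(C)C)[C@@H](c2ccc(OCc4ccccc4)c(OC)c2)O3)[C@H](O[C@@H]2C[C@H](C)CC[C@H]2C(C)C)O1
F3 | step 23 | (R)-4-(ArB-CH2)oxolan-2-one | O=C1C[C@@H](Cc2cc(OC)c3c(c2)[C@H](CO[Si](C)(C)C(C)(C)C)[C@@H](c2ccc(OCc4ccccc4)c(OC)c2)O3)CO1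
F4 | step 23 | lithium enolate of F3 | [Li]OC1=C[C@@H](Cc2cc(OC)c3c(c2)[C@H](CO[Si](C)(C)C(C)(C)C)[C@@H](c2ccc(OCc4ccccc4)c(OC)c2)O3)CO1
F5 | step 6 | methyl 4-{[(2S)-1-[4-(benzyloxy)-3-methoxyphenyl]-1-oxo-3-(TBS-oxy)propan-2-yl]oxy}-3-methoxybenzoate | CC(C)(C)[Si](C)(C)OC[C@H](Oc1ccc(C(=O)OC)cc1OC)C(=O)c1ccc(OCc2ccccc2)c(OC)c1
F6 | step 21 | 2-chloro-1,3-dithiane | ClC1SCCCS1
F7 | step 21 | ArB-MgBr (arylmagnesium bromide from 30) | Br[Mg]c1cc(OC)c2c(c1)[C@H](CO[Si](C)(C)C(C)(C)C)[C@@H](c1ccc(OCc3ccccc3)c(OC)c1)O2
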